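(The constants are those of an exercise; the result is computed.)

We compare two half-lives: how fast links form and how fast they are lost.

    second end groups + links → over-reaction product (k1 = 0.143 L mol⁻¹ min⁻¹)
    first end groups + second end groups → links + by-product (k2 = 0.756 L mol⁻¹ min⁻¹)

| setting | west | south-west | east |
|---|---|---|---|
| first end groups | 0.10 M | 0.10 M | 0.10 M |
| second end groups | 0.900 equiv | 2.20 equiv | 5.60 equiv |
| time | 30 min | 30 min | 30 min |

- which of the two there is more of at the end, west (over-reaction product / links)
- which of the two there is more of at the end, south-west (over-reaction product / links)
- which of the two there is more of at the end, east (over-reaction product / links)
- links at the end, in percent of the first end groups charged, west
- links at the end, in percent of the first end groups charged, south-west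
- links at the end, in percent of the first end groups charged, east

In west, with second end groups held as charged, first end groups halve in 10 min by the linking step alone and links halve in 54 min by over-reaction alone, so links last longer than first end groups. The ratio of these two times is the selectivity factor S, 5.29: the linking constant over the over-reaction constant. Both steps carry the same factor of second end groups, so that factor cancels.

Let a and l be first end groups and links, as fractions of first end groups charged. Making over losing is then S·a/l, so links rise while l/a is under S and fall beyond it. For these constants, the charge of second end groups changes the pace along this path, not the path.

Our reckoning puts the top at l = 67.8%, where a = 12.8%. Each first end group linked costs one second end group, and each over-reaction costs another, so reaching the top costs 1.07 equiv. West is charged with 0.900 equiv, less than that, so west stops short of the top. South-west and east can pay, but our reckoning stops there: it gives no position at 30 min.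

The forecast went further, with “Treat the second end groups as a shared” "clock". It gave links of 56.3% in west, 64% in south-west and 20.2% in east, with more links in west, more links in south-west and more over-reaction product in east.

The flask gives links of 56.3% in west, 64.0% in south-west and 20.2% in east, with more links in west, more links in south-west and more over-reaction product in east, so the forecast held. In south-west, links were made 6.26 times faster than lost at 4.44 min, but that ratio was 0.424 at the end. There l/a is 12.5, above S, so south-west is past its top.

Now leave south-west until 50 min. Holding its end rate steady, with second end groups at 42.8% of their charge, links lose 9.9 percentage points, which leaves about 54.1%. The computed result is 53.5%.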